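The α-methylene group of target 26 stays masked as its PhSH adduct (24) and is released last by sulfoxide elimination. The O3 acetate and the O9 angelate go on one after the other, and no protecting group is needed after the ring expansion.
The C9–C10 disconnection leads from the ten-membered carbocycle 21 to the eight-membered lactone 18. In 18, C9 is parked as the acyl group on O3 and C3 carries the chain C2–C1–C10(I)–C14; SmI2 moves the acyl carbon from O3 to C10 (ring expansion 8 → 10).
Enabling feature: O3 stands 1,5 to C9, so O3–C3–C2–C1–C10–C9 is a six-membered array. The cis (Z) C4=C5 bond fits the eight-membered ring O3–C3–C4=C5–C6–C7–C8–C9, and the size of that ring enforces the geometry.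
Lactone 18 comes from ring-closing metathesis (C4=C5) of ester 17, made from acid 11 (from butenolide 1: C5–C7, C11, C12) and allylic alcohol 16 (from γ-valerolactone 12: C1–C3, C10, C14).
Order of rings: γ-lactone (present in 1), then the eight-membered lactone (step 13), then the transient oxane and the ten-membered carbocycle (step 14).

Key step: step 14

Remark 1: germacrane numbering is used for atoms (ring C1–C10, lactone carbons C11–C13, C14 = methyl on C10, C15 = methyl on C4).
Remark 2 (assumption): the iodine-bearing carbon (future C10) is carried as both epimers from racemic 12 and is written without a descriptor, because step 14 erases it. The sulfur centre of sulfoxide 25 is likewise undefined.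

Step 1
Reactants: 1 (S)-5-(hydroxymethyl)furan-2(5H)-one
Product: 2 (S)-5-{[(tert-butyldimethylsilyl)oxy]methyl}furan-2(5H)-one
Conditions: TBSCl, imidazole, DMF, 0 °C → rt
Reagents that add atoms: tert-butyldimethylsilyl chloride, CC(C)(C)[Si](C)(C)Cl
Why: Silyl ether protection of the primary alcohol gives a bulky side chain that shields one butenolide face, and the stereocentre (future C6) comes from the chiral pool.

Step 2
Reactants: 3 tert-butyl acetate
Product: 5 tert-butyl[(1-tert-butoxyethenyl)oxy]dimethylsilane, via lithium enolate 4 (not isolated)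
Conditions: LiN(i-Pr)2, THF, −78 °C; TBSCl, DMPU, −78 °C → rt
Reagents that add atoms: tert-butyldimethylsilyl chloride, CC(C)(C)[Si](C)(C)Cl
Why: O-silylation of a lithium ester enolate in the presence of DMPU is the standard way to form a ketene silyl acetal.

Step 3
Reactants: 2 (S)-5-{[(tert-butyldimethylsilyl)oxy]methyl}furan-2(5H)-one; 5 tert-butyl[(1-tert-butoxyethenyl)oxy]dimethylsilane
Product: 7 tert-butyl 2-[(2S,3S,4S)-2-{[(tert-butyldimethylsilyl)oxy]methyl}-5-oxo-4-[(phenylsulfanyl)methyl]oxolan-3-yl]acetate, via silyl ketene acetal 6 (not isolated)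
Conditions: TBSOTf (5 mol %), CH2Cl2, −78 °C; then PhSCH2Cl, ZnBr2 (10 mol %), −78 °C → rt
Reagents that add atoms: chloromethyl phenyl sulfide, ClCSc1ccccc1
Why: Mukaiyama–Michael addition anti to the C6 side chain sets C7, and Lewis-acid phenylthiomethylation of 6 anti to the new C7 substituent sets C11 and brings in C13 as a masked methylene.

Step 4
Reactants: 7 tert-butyl 2-[(2S,3S,4S)-2-{[(tert-butyldimethylsilyl)oxy]methyl}-5-oxo-4-[(phenylsulfanyl)methyl]oxolan-3-yl]acetate
Product: 8 tert-butyl 2-[(2S,3S,4S)-2-(hydroxymethyl)-5-oxo-4-[(phenylsulfanyl)methyl]oxolan-3-yl]acetate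
Conditions: HF·pyridine, THF, 0 °C → rt
Reagents that add atoms: none
Why: Fluoride-mediated desilylation under non-basic conditions leaves the tert-butyl ester, the lactone and the β-sulfanyl unit untouched.

Step 5
Reactants: 8 tert-butyl 2-[(2S,3S,4S)-2-(hydroxymethyl)-5-oxo-4-[(phenylsulfanyl)methyl]oxolan-3-yl]acetate
Product: 9 tert-butyl 2-[(2S,3S,4S)-2-formyl-5-oxo-4-[(phenylsulfanyl)methyl]oxolan-3-yl]acetate
Conditions: Dess–Martin periodinane, CH2Cl2, 0 °C → rt
Reagents that add atoms: none
Why: Dess–Martin oxidation works under neutral conditions, tolerates aryl alkyl sulfides and should not epimerise the α-acyloxy aldehyde centre C6.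

Step 6
Reactants: 9 tert-butyl 2-[(2S,3S,4S)-2-formyl-5-oxo-4-[(phenylsulfanyl)methyl]oxolan-3-yl]acetate
Product: 10 tert-butyl 2-[(2R,3S,4S)-2-ethenyl-5-oxo-4-[(phenylsulfanyl)methyl]oxolan-3-yl]acetate
Conditions: Ph3PCH3Br, KN(SiMe3)2, THF, −78 → 0 °C
Reagents that add atoms: methyltriphenylphosphonium bromide, C[P+](c1ccccc1)(c1ccccc1)c1ccccc1.[Br-]
Why: Wittig methylenation with one equivalent of ylide at low temperature takes the aldehyde much faster than either ester carbonyl (C6 keeps its spatial arrangement; only its descriptor changes).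

Step 7
Reactants: 10 tert-butyl 2-[(2R,3S,4S)-2-ethenyl-5-oxo-4-[(phenylsulfanyl)methyl]oxolan-3-yl]acetate
Product: 11 2-[(2R,3S,4S)-2-ethenyl-5-oxo-4-[(phenylsulfanyl)methyl]oxolan-3-yl]acetic acid
Conditions: CF3CO2H, CH2Cl2, 0 °C → rt
Reagents that add atoms: none
Why: Acidolysis of the tert-butyl ester frees the C9 carboxyl group without opening the γ-lactone.

Step 8
Reactants: 12 γ-valerolactone (racemic)
Product: 13 4-hydroxy-N-methoxy-N-methylpentanamide
Conditions: MeNH(OMe)·HCl, i-PrMgCl, THF, −20 °C
Reagents that add atoms: N,O-dimethylhydroxylamine hydrochloride, CNOC.Cl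
Why: Aminolysis of a lactone with the magnesium amide of N,O-dimethylhydroxylamine is the standard Weinreb amide formation.

Step 9
Reactants: 13 4-hydroxy-N-methoxy-N-methylpentanamide
Product: 14 4-iodo-N-methoxy-N-methylpentanamide
Conditions: I2, PPh3, imidazole, CH2Cl2, 0 °C
Reagents that add atoms: iodine, II
Why: Appel-type iodination converts the secondary alcohol into the iodide under neutral conditions.

Step 10
Reactants: 14 4-iodo-N-methoxy-N-methylpentanamide
Product: 15 6-iodo-2-methylhept-1-en-3-one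
Conditions: CH2=C(CH3)MgBr, THF, −40 → 0 °C; aq. NH4Cl
Reagents that add atoms: isopropenylmagnesium bromide, C=C(C)[Mg]Br
Why: In the Weinreb ketone synthesis the chelated adduct sets the enone free only on work-up, so over-addition and base-induced reactions of the γ-iodo ketone are avoided.

Step 11
Reactants: 15 6-iodo-2-methylhept-1-en-3-one
Product: 16 (3R)-6-iodo-2-methylhept-1-en-3-ol
Conditions: (S)-2-methyl-CBS-oxazaborolidine (15 mol %), catecholborane, toluene, −78 °C
Reagents that add atoms: none
Why: Corey–Bakshi–Shibata reduction treats the isopropenyl group as the large substituent and sets (3R) by reagent control, and catecholborane at low temperature avoids hydroboration.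

Step 12
Reactants: 11 2-[(2R,3S,4S)-2-ethenyl-5-oxo-4-[(phenylsulfanyl)methyl]oxolan-3-yl]acetic acid; 16 (3R)-6-iodo-2-methylhept-1-en-3-ol
Product: 17 (3R)-6-iodo-2-methylhept-1-en-3-yl 2-[(2R,3S,4S)-2-ethenyl-5-oxo-4-[(phenylsulfanyl)methyl]oxolan-3-yl]acetate
Conditions: DCC, DMAP (cat.), CH2Cl2, 0 °C → rt (16 used directly after its preparation)
Reagents that add atoms: none
Why: Steglich esterification joins an unhindered acid to the secondary allylic alcohol with retention at C3 and is mild enough for the δ-iodo alcohol.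

Step 13
Reactants: 17 (3R)-6-iodo-2-methylhept-1-en-3-yl 2-[(2R,3S,4S)-2-ethenyl-5-oxo-4-[(phenylsulfanyl)methyl]oxolan-3-yl]acetate
Product: 18 bicyclic dilactone: (4Z)-eight-membered lactone O3–C9 trans-fused at C6/C7 to the γ-lactone (3R,6S,7S,11S) with a 3-iodobutyl chain on C3 and a phenylsulfanyl group on C13
Conditions: second-generation Hoveyda–Grubbs catalyst RuCl2(H2IMes)(=CH-C6H4-2-O-i-Pr) (10 mol %), toluene (1 mM), 80 °C, argon sparge
Reagents that add atoms: none
Why: Ring-closing metathesis of the vinyl and isopropenyl groups builds the trisubstituted C4=C5 bond, and an eight-membered ring can hold only the Z olefin that the target needs.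

Step 14
Reactants: 18 bicyclic dilactone with 3-iodobutyl chain on C3
Product: 21 (3R,4Z,6S,7S,10R,11S)-3-hydroxy-9-oxo-13-(phenylsulfanyl)germacr-4-en-12,6-olide, via alkylsamarium diiodide 19 (not isolated), via samarium hemiketalate 20 (not isolated)
Conditions: SmI2 (2.5 equiv), HMPA (10 equiv), THF, −78 °C, slow addition of 18, then −20 °C; pH 7 phosphate buffer
Reagents that add atoms: none
Why: SmI2/HMPA reduces the secondary iodide by two single-electron transfers to the configurationally labile alkylsamarium 19, which adds to the C9 lactone carbonyl and forms the C9–C10 bond; hemiketalate 20 then releases O3 from C9, so O3 leaves the ring while C2, C1 and C10 enter it and the eight-membered lactone becomes the ten-membered carbocycle. The closest known reaction type is the SmI2-promoted intramolecular nucleophilic acyl substitution of halo-substituted esters and lactones, established for acyl transfer through six-membered transition states and for ring expansion to medium carbocycles. The ring closed directly is the oxane O3–C3–C2–C1–C10–C9 (6-exo-trig attack on the carbonyl, giving the 11-oxabicyclo[5.3.1]undecene core of 20), and the ten-membered ring is closed by the same bond and set free by C9–O3 scission. C10 is the only new stereocentre: in the chair-like transition state the C3–C4 and C9–C8 bonds must take the 1,3-diaxial positions (the only span an eight-membered ring allows) and the C14 methyl sits equatorial, so the (3R)-carbinol centre relays to (10R) and both iodide epimers converge through 19 (Curtin–Hammett). The step needs chemoselectivity for C9 over the C12 carbonyl and for anion formation over radical attack on C4=C5; the first is secured because only C9 lies within six-membered reach, the second by the methyl-blocked C4 and the fast HMPA-accelerated second electron transfer at high SmI2 concentration. Because C9 stays masked as the trivalent samarium hemiketalate until the buffered quench, neither further reduction nor epimerisation at C10 should occur in the flask.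

Step 15
Reactants: 21 (3R,4Z,6S,7S,10R,11S)-3-hydroxy-9-oxo-13-(phenylsulfanyl)germacr-4-en-12,6-olide
Product: 22 (3S,4Z,6S,7S,10R,11S)-3-acetoxy-9-oxo-13-(phenylsulfanyl)germacr-4-en-12,6-olide
Conditions: AcOH, PPh3, DIAD, toluene, 0 °C → rt
Reagents that add atoms: acetic acid, CC(=O)O
Why: Mitsunobu esterification of the secondary allylic alcohol proceeds by SN2 inversion, which turns the relay centre (3R) into the required (3S) and installs the acetate in the same operation.

Step 16
Reactants: 22 (3S,4Z,6S,7S,10R,11S)-3-acetoxy-9-oxo-13-(phenylsulfanyl)germacr-4-en-12,6-olide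
Product: 23 (3S,4Z,6S,7S,9S,10R,11S)-3-acetoxy-9-hydroxy-13-(phenylsulfanyl)germacr-4-en-12,6-olide
Conditions: LiBH(s-Bu)3, THF, −78 °C; aq. NH4Cl
Reagents that add atoms: none
Why: Bulky-hydride ketone reduction should follow the Felkin–Anh model, with peripheral attack anti to the C10–C1 bond giving the 9,10-anti (9S) alcohol, while acetate and lactone survive at −78 °C.

Step 17
Reactants: 23 (3S,4Z,6S,7S,9S,10R,11S)-3-acetoxy-9-hydroxy-13-(phenylsulfanyl)germacr-4-en-12,6-olide
Product: 24 (3S,4Z,6S,7S,9S,10R,11S)-3-acetoxy-9-angeloyloxy-13-(phenylsulfanyl)germacr-4-en-12,6-olide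
Conditions: angelic acid, 2,4,6-trichlorobenzoyl chloride, Et3N, toluene, rt; then 23, 80 °C
Reagents that add atoms: angelic acid, C/C=C(/C)C(=O)O
Why: Yamaguchi esterification through the mixed anhydride without a nucleophilic catalyst acylates hindered alcohols and avoids isomerisation of the Z-configured angelate to the tiglate.

Step 18
Reactants: 24 (3S,4Z,6S,7S,9S,10R,11S)-3-acetoxy-9-angeloyloxy-13-(phenylsulfanyl)germacr-4-en-12,6-olide
Product: 26 (3S,4Z,6R,7S,9S,10R)-3-acetoxy-9-angeloyloxygermacra-4,11(13)-dien-12,6-olide (CNP0173235.1), via sulfoxide 25 (not isolated)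
Conditions: mCPBA (1.0 equiv), CH2Cl2, −78 °C; then toluene, 110 °C
Reagents that add atoms: none
Why: Sulfur is oxidised far faster than the deactivated olefins, and the thermal syn-elimination of the sulfoxide can take only H11, which unveils the exocyclic C11=C13 bond under base-free conditions.

Compound list
1 | (S)-5-(hydroxymethyl)furan-2(5H)-one | O=C1C=C[C@@H](CO)O1 | starting material
2 | (S)-5-{[(tert-butyldimethylsilyl)oxy]methyl}furan-2(5H)-one | O=C1C=C[C@@H](CO[Si](C)(C)C(C)(C)C)O1 | intermediate
3 | tert-butyl acetate | CC(=O)OC(C)(C)C | starting material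
4 | lithium 1-tert-butoxyethen-1-olate (lithium enolate of 3) | [Li]OC(=C)OC(C)(C)C | intermediate
5 | tert-butyl[(1-tert-butoxyethenyl)oxy]dimethylsilane | C=C(OC(C)(C)C)O[Si](C)(C)C(C)(C)C | intermediate
6 | tert-butyl 2-[(2S,3S)-5-[(tert-butyldimethylsilyl)oxy]-2-{[(tert-butyldimethylsilyl)oxy]methyl}-2,3-dihydrofuran-3-yl]acetate | CC(C)(C)[Si](C)(C)OC1=C[C@H](CC(=O)OC(C)(C)C)[C@@H](CO[Si](C)(C)C(C)(C)C)O1 | intermediate
7 | tert-butyl 2-[(2S,3S,4S)-2-{[(tert-butyldimethylsilyl)oxy]methyl}-5-oxo-4-[(phenylsulfanyl)methyl]oxolan-3-yl]acetate | C(Sc1ccccc1)[C@@H]2C(=O)O[C@H](CO[Si](C)(C)C(C)(C)C)[C@H]2CC(=O)OC(C)(C)C | intermediate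
8 | tert-butyl 2-[(2S,3S,4S)-2-(hydroxymethyl)-5-oxo-4-[(phenylsulfanyl)methyl]oxolan-3-yl]acetate | C(Sc1ccccc1)[C@@H]2C(=O)O[C@H](CO)[C@H]2CC(=O)OC(C)(C)C | intermediate
9 | tert-butyl 2-[(2S,3S,4S)-2-formyl-5-oxo-4-[(phenylsulfanyl)methyl]oxolan-3-yl]acetate | C(Sc1ccccc1)[C@@H]2C(=O)O[C@H](C=O)[C@H]2CC(=O)OC(C)(C)C | intermediate
10 | tert-butyl 2-[(2R,3S,4S)-2-ethenyl-5-oxo-4-[(phenylsulfanyl)methyl]oxolan-3-yl]acetate | C(Sc1ccccc1)[C@@H]2C(=O)O[C@H](C=C)[C@H]2CC(=O)OC(C)(C)C | intermediate
11 | 2-[(2R,3S,4S)-2-ethenyl-5-oxo-4-[(phenylsulfanyl)methyl]oxolan-3-yl]acetic acid | C(Sc1ccccc1)[C@@H]2C(=O)O[C@H](C=C)[C@H]2CC(=O)O | intermediate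
12 | γ-valerolactone (5-methyloxolan-2-one, racemic) | CC1CCC(=O)O1 | starting material
13 | 4-hydroxy-N-methoxy-N-methylpentanamide | CC(O)CCC(=O)N(C)OC | intermediate
14 | 4-iodo-N-methoxy-N-methylpentanamide | CC(I)CCC(=O)N(C)OC | intermediate
15 | 6-iodo-2-methylhept-1-en-3-one | CC(I)CCC(=O)C(C)=C | intermediate
16 | (3R)-6-iodo-2-methylhept-1-en-3-ol (both C6 epimers) | C=C(C)[C@H](O)CCC(C)I | intermediate
17 | (3R)-6-iodo-2-methylhept-1-en-3-yl 2-[(2R,3S,4S)-2-ethenyl-5-oxo-4-[(phenylsulfanyl)methyl]oxolan-3-yl]acetate | C(Sc1ccccc1)[C@@H]2C(=O)O[C@H](C=C)[C@H]2CC(=O)O[C@H](CCC(C)I)C(C)=C | intermediate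
18 | bicyclic dilactone: (4Z)-eight-membered lactone (O3–C9) trans-fused at C6/C7 to the γ-lactone; 3R,6S,7S,11S; 3-iodobutyl on C3, SPh on C13 | C(Sc1ccccc1)[C@@H]2C(=O)O[C@@H]3/C=C(/C)[C@@H](CCC(C)I)OC(=O)C[C@@H]23 | intermediate
19 | alkylsamarium diiodide derived from 18 (C10–SmI2) | C(Sc1ccccc1)[C@@H]2C(=O)O[C@@H]3/C=C(/C)[C@@H](CCC(C)[Sm](I)I)OC(=O)C[C@@H]23 | intermediate
20 | samarium hemiketalate with 11-oxabicyclo[5.3.1]undecene core (O3 bridges C3 and C9; 3R,10R) | C(Sc1ccccc1)[C@@H]2C(=O)O[C@@H]3/C=C(/C)[C@H]4CC[C@@H](C)[C@](O[Sm](I)I)(O4)C[C@@H]23 | intermediate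
21 | (3R,4Z,6S,7S,10R,11S)-3-hydroxy-9-oxo-13-(phenylsulfanyl)germacr-4-en-12,6-olide | C(Sc1ccccc1)[C@@H]2C(=O)O[C@@H]3/C=C(/C)[C@H](O)CC[C@@H](C)C(=O)C[C@@H]23 | intermediate
22 | (3S,4Z,6S,7S,10R,11S)-3-acetoxy-9-oxo-13-(phenylsulfanyl)germacr-4-en-12,6-olide | C(Sc1ccccc1)[C@@H]2C(=O)O[C@@H]3/C=C(/C)[C@@H](OC(C)=O)CC[C@@H](C)C(=O)C[C@@H]23 | intermediate
23 | (3S,4Z,6S,7S,9S,10R,11S)-3-acetoxy-9-hydroxy-13-(phenylsulfanyl)germacr-4-en-12,6-olide | C(Sc1ccccc1)[C@@H]2C(=O)O[C@@H]3/C=C(/C)[C@@H](OC(C)=O)CC[C@@H](C)[C@@H](O)C[C@@H]23 | intermediate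
24 | (3S,4Z,6S,7S,9S,10R,11S)-3-acetoxy-9-angeloyloxy-13-(phenylsulfanyl)germacr-4-en-12,6-olide | C(Sc1ccccc1)[C@@H]2C(=O)O[C@@H]3/C=C(/C)[C@@H](OC(C)=O)CC[C@@H](C)[C@@H](OC(=O)/C(C)=C\C)C[C@@H]23 | intermediate
25 | 13-(phenylsulfinyl) analogue of 24 (sulfoxide, sulfur undefined) | C(S(=O)c1ccccc1)[C@@H]2C(=O)O[C@@H]3/C=C(/C)[C@@H](OC(C)=O)CC[C@@H](C)[C@@H](OC(=O)/C(C)=C\C)C[C@@H]23 | intermediate
26 | (3S,4Z,6R,7S,9S,10R)-3-acetoxy-9-angeloyloxygermacra-4,11(13)-dien-12,6-olide (CNP0173235.1) | C=C1C(=O)O[C@@H]2/C=C(/C)[C@@H](OC(C)=O)CC[C@@H](C)[C@@H](OC(=O)/C(C)=C\C)C[C@@H]12 | target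

Total step count: 18. Longest linear sequence: 13 steps (1, 3, 4, 5, 6, 7, 12, 13, 14, 15, 16, 17, 18).

Steps most likely to fail

Step 14. Three processes could spoil it:
- premature hydrogen abstraction or protonation at C10, which gives simple deiodination;
- radical attack on the C4=C5 bond before the second electron transfer;
- erosion of the C10 selectivity, because the equatorial preference of the methyl group in the oxane transition state is modest.

The fallback replaces ring expansion by direct macrocyclic acylation and sets out from 18. Thiolysis of the eight-membered lactone with Me2AlSEt would give the S-ethyl thioester with free (3R)-hydroxyl F1; a γ-lactone opened in passing closes again on work-up. Mitsunobu inversion with AcOH gives the (3S)-acetate thioester F2. Zinc insertion (Zn, LiCl, THF) gives the alkylzinc iodide F3. An intramolecular Fukuyama ketone synthesis (PdCl2(PPh3)2, toluene, high dilution) then closes the same C9–C10 bond and comes back to the route at 22, where C10 is adjusted by base equilibration.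

Step 13. The likely problems are oligomerisation by cross metathesis, slow engagement of the 1,1-disubstituted olefin, and the unfavourable s-trans ester conformer. The fallback makes the olefin first and closes the ring by lactonisation. It sets out from 9 and 14.
- Stork–Zhao olefination of 9 with (1-iodoethyl)triphenylphosphonium iodide and NaN(SiMe3)2 gives the (Z)-vinyl iodide F4.
- Reduction of 14 with i-Bu2AlH gives 4-iodopentanal F5.
- Nozaki–Hiyama–Kishi coupling of F4 with F5 (CrCl2, NiCl2 cat., chiral sulfonamide ligand to favour 3R) gives the allylic alcohol F6 with retention of the olefin geometry.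
- CF3CO2H frees the seco acid F7.
- Shiina macrolactonisation (2-methyl-6-nitrobenzoic anhydride, DMAP, high dilution) comes back at 18.

Step 16. Hydride delivery to the flexible ten-membered ketone may show poor or reversed facial selectivity. The fallback accepts the other face and corrects it during the esterification. It sets out from 22. Reduction with a small hydride (NaBH4, MeOH, −40 °C) or separation of the epimers provides the (9R)-alcohol F8. Mitsunobu esterification of F8 with angelic acid (PPh3, DIAD) inverts C9 and comes back at 24.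

Further compounds
F1 | step 14 | S-ethyl thioester of the seco acid with free (3R)-hydroxyl, (Z)-olefin and secondary iodide | C(Sc1ccccc1)[C@@H]2C(=O)O[C@H](/C=C(/C)[C@H](O)CCC(C)I)[C@H]2CC(=O)SCC
F2 | step 14 | (3S)-acetate of the seco S-ethyl thioester | C(Sc1ccccc1)[C@@H]2C(=O)O[C@H](/C=C(/C)[C@@H](OC(C)=O)CCC(C)I)[C@H]2CC(=O)SCC
F3 | step 14 | alkylzinc iodide derived from F2 | C(Sc1ccccc1)[C@@H]2C(=O)O[C@H](/C=C(/C)[C@@H](OC(C)=O)CCC(C)[Zn]I)[C@H]2CC(=O)SCC
F4 | step 13 | tert-butyl 2-[(2S,3S,4S)-2-[(Z)-2-iodoprop-1-enyl]-5-oxo-4-[(phenylsulfanyl)methyl]oxolan-3-yl]acetate | C(Sc1ccccc1)[C@@H]2C(=O)O[C@H](/C=C(/C)I)[C@H]2CC(=O)OC(C)(C)C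
F5 | step 13 | 4-iodopentanal | CC(I)CCC=O
F6 | step 13 | tert-butyl ester of the (3R,4Z)-seco hydroxy acid | C(Sc1ccccc1)[C@@H]2C(=O)O[C@H](/C=C(/C)[C@H](O)CCC(C)I)[C@H]2CC(=O)OC(C)(C)C
F7 | step 13 | (3R,4Z)-seco hydroxy acid | C(Sc1ccccc1)[C@@H]2C(=O)O[C@H](/C=C(/C)[C@H](O)CCC(C)I)[C@H]2CC(=O)O
F8 | step 16 | (3S,4Z,6S,7S,9R,10R,11S)-3-acetoxy-9-hydroxy-13-(phenylsulfanyl)germacr-4-en-12,6-olide | C(Sc1ccccc1)[C@@H]2C(=O)O[C@@H]3/C=C(/C)[C@@H](OC(C)=O)CC[C@@H](C)[C@H](O)C[C@@H]23
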